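The closed, stirred vessel holds substrate, partner at 1.10 equiv and protic impurity at 8.00 mM, and you want to know how much target stands in it at the end.

| flask | substrate | partner | protic impurity | temperature | remark | time |
|---|---|---|---|---|---|---|
| grey | 0.20 M | 1.1 equiv | 8 mM | 50 °C | run made earlier |  |
| gamma | 0.40 M | 1.10 equiv | 8.00 mM | 50 °C |  | 25 min |
| alpha | 0.40 M | 1.10 equiv | 8.00 mM | −10 °C |  | 25 min |
| theta | 0.40 M | 1.10 equiv | 8.00 mM | 20 °C |  | 25 min |

grey run (percent of the substrate charged)

| time / min | target / % |
|---|---|
| 0.167 | 20.3 |
| 0.417 | 36.1 |
| 0.667 | 38.9 |
| 1.00 | 40.9 |
| 1.50 | 42.5 |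
| 2.00 | 40.4 |
| 2.50 | 42.9 |

(scatter of a reading: 1 percentage point)

- the flask that comes out highest in amount of target, in percent of the substrate charged, or "all alike" when all lie within 1.5 percentage points (gamma / alpha / theta / all alike)
- target at the end, in percent of the substrate charged, gamma
- target at the end, in percent of the substrate charged, alpha
- target at the end, in percent of the substrate charged, theta

- the earlier runs do not show what temperature does; that part of a forecast is a guess

The grey run climbs and then stands: its last reading is 42.9 %, although partner was charged at 1.1 equiv. So suppose that partner, not substrate, is the real limiting reagent, and that each protic impurity takes one partner away. The usable partner in grey is then 0.212 M. Divide it by the target made, and the last reading gives 2.47. Gamma has 0.432 M of usable partner, so at that figure it would end at 43.7 %.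

The weak link is that single reading, which carries a scatter of 1 percentage point. But the 4 readings from 1.00 min on wander without a trend, so take their mean, 41.7 %. The partner price, usable partner spent per target made, then reads 2.54. My figure for gamma becomes 42.5 %, and it assumes that the price survives a doubling of concentration at the same temperature. The earlier runs show nothing of temperature, so I give no number for alpha or theta.

The forecast, holding that “Doubling concentration favours the bimolecular path”, names theta as highest and gives gamma 56 %, alpha 45 % and theta 65 %, so its gamma stands higher than mine.

The flasks end at gamma 45.9 %, alpha 3.01 % and theta 66.0 %, with theta highest.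

    partner → second intermediate (k = 0.00678 s⁻¹, Ea = 91.0 kJ mol⁻¹)
    2 second intermediate → homo product (k = 0.0781 M⁻¹ s⁻¹, Ea = 67.0 kJ mol⁻¹)
    partner + protic impurity → quenched reagent (k = 0.393 M⁻¹ s⁻¹, Ea = 50.0 kJ mol⁻¹)
    substrate ⇌ open intermediate (K = 1.30, k = 0.00781 s⁻¹, Ea = 92.0 kJ mol⁻¹, ΔH = −6.00 kJ mol⁻¹)
    open intermediate + second intermediate → target (k = 0.119 M⁻¹ s⁻¹, Ea = 52.0 kJ mol⁻¹)
    (constants at 20 °C)

Gamma keeps 0 % of its partner, and its price comes to 2.35 against the 2.54 read from grey, so its target lies 3.4 points above my figure. Theta also keeps 0 % of its partner at 25.0 min, at a price of 1.64. The neighbouring flask is theta read at 6.0 min, with 8.5 % of its partner left. It has spent 0.394 M of usable partner, which at the price of theta at its end reckons to 60.3 % target. The neighbouring flask holds less than that, 53.1 %, with 0.0243 M of second intermediate standing beside it.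

The numbers in the tables are calculated on assumed constants; the scatter is artificial.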